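In a one-step world starting material passes straight to target, and the question of spacing has two limiting versions that can be solved in the head.

| setting | midnight | summer | dawn | larch | oak | elm |
|---|---|---|---|---|---|---|
| starting material | 20 mM (in portions, 3) | 20 mM (in portions, 3) | 20 mM (in portions, 3) | 20 mM (in portions, 3) | 20 mM (in portions, 3) | 20 mM (in portions, 3) |
| precatalyst | 0.013 mol% | 0.03 mol% | 0.02 mol% | 0.02 mol% | 0.02 mol% | 0.02 mol% |
| impurity | 1.1 µM | 1.1 µM | 2.2 µM | 1.1 µM | 1.1 µM | 1.1 µM |
| remark | run made earlier; portions every 0.80 h | run made earlier; portions every 0.80 h | run made earlier; portions every 0.80 h | the portions of starting material follow each other after 0.80 h, the first at the start | the portions of starting material follow each other after 1.5 h, the first at the start | the portions of starting material follow each other after 3.0 h, the first at the start |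
| time |  |  |  | 12 h | 12 h | 12 h |

- midnight (time / h: target / %, starting material / %): 0.833: 0.4, 67.9; 2.00: 1.8, 99.9; 4.00: 2.8, 98.3; 6.00: 6.8, 93.1; 8.00: 9.8, 90.0; 12.0: 17.3, 82.9; 15.0: 20.3, 76.4
- summer (time / h: target / %, starting material / %): 0.833: 0.1, 66.8; 2.00: 3.0, 96.4; 4.00: 16.2, 84.2; 6.00: 26.3, 72.7; 8.00: 39.3, 60.0; 12.0: 59.1, 36.9; 15.0: 73.9, 19.5
- dawn (time / h: target / %, starting material / %): 1.33: 0.9, 66.3; 4.00: 2.2, 96.6; 6.00: 6.5, 94.8; 10.0: 12.7, 84.9; 15.0: 23.7, 73.0

(scatter of a reading: 1 percentage point)

- "hardly changes" means that all values lie within two and a half points (for a concentration: within two and a half percent of the largest)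

1. amount of target at the end, in percent of the starting material charged for larch, oak, elm, in this order
2. how the row runs (rises all the way / hardly changes / rises, then falls / falls all the way / falls, then rises)

The reckoning is easiest with the fraction left. If the step is first order in [starting material] (pseudo-first-order at fixed catalyst), that fraction falls by the same factor each hour. Each portion then works from its own addition and the average portion starts one interval late, so a wider spacing gives a falling row. If the step is zero order, the fraction left falls by the same amount each hour, and spacing cancels while any starting material stands: a flat row.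

The summer run shows where the real flask lies. Its first-order constant goes from 0.0847 h⁻¹ to 0.161 h⁻¹, nearly twice as much, while its straight-line fall goes from 0.0605 h⁻¹ to 0.0579 h⁻¹ of the charge. So the flask sits near the zero-order end, at least down to 19.5% left.

Midnight and summer share one impurity level, and their straight-line rates, read across by loading to 0.02 mol%, give 0.412 of the way between them, or 0.0310 h⁻¹ of the charge. For elm the low-water mark, the fraction of the charge left just before the second portion if that rate ran from the start, is 24.0%, lower than the 48.1% reckoned the same way for the moment before the last portion. That mark is 4.5 percentage points higher than the 19.5% where summer still ran straight, a narrow clearance. The row should therefore be flat. The same reading across, applied to target at 12.0 h, gives 34.5% for each flask.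

The forecast put 31%, 31% and 31%, a row that hardly changes, and held that “Spacing shouldn't matter unless the induction depends on dosing”. Its shape is the one reckoned here; its level lies lower.

Larch, oak and elm give 34.7%, 34.6% and 34.2%, and the row hardly changes.

    starting material + enzyme → target + enzyme, rate k1*[starting material]*[enzyme]/(1 + ([starting material]/Km1)) (0.797 mM, k = 320 L mol⁻¹ s⁻¹)
    target ⇌ isomer of the product (K = 1.51, k = 3.64 × 10⁻⁶ s⁻¹)
    precatalyst ⇌ enzyme (K = 0.400, k = 9.27 × 10⁻⁵ s⁻¹)
    enzyme + impurity → spent catalyst (k = 7280 L mol⁻¹ s⁻¹)

Just before its last portion elm holds 51.9% at 6.00 h, 3.8 points above the 48.1% that its low-water mark carries forward to that moment; for oak the same reckoning before the last portion gives 57.4%, and oak holds 62.0% at 3.00 h. In larch at 12.0 h target is made 8.25 times faster than it is used up, each step taken net, and its forward half-life towards isomer of the product, 53 h, is long against the 12 h of the run. Isomer of the product ends oak at 2.32%.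

The data are simulated with constants of no real substance; scatter was added.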